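**Strategy.** The route rests on disconnecting the C10=C11 enone bond of the cyclopentenone ring (C8–C12, prostanoid numbering). Both carbons are unsubstituted CH, so the ring can be unzipped to an acyclic trienone with an acryloyl group on C8 and a vinyl group on C12. Ring-closing metathesis then forms the ring, the conjugated enone and the finished target in one operation, sparing the hindered E-C13=C14 olefin, the 15-acetate and the free acid. The precursor is assembled in one stereodefining step: an iridium/amine dual-catalytic α-allylation joins 9-oxononanoic acid to a bis-allylic alcohol carrying the intact ω-chain, setting C8 and C12 together.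

Key step: step 7

Assumption: the iridium ligand is taken to induce the same sense at C12 with the alkenyl vinyl carbinol 5 as with aryl vinyl carbinols; since the ligand (C12) and the amine (C8) act independently, the antipodal ligand alone would be substituted if the sense proved opposite.

**Step 1**
Reactants: 1 (S)-oct-1-en-3-ol
Product: 2 (S)-oct-1-en-3-yl acetate
Conditions: Ac2O, pyridine, DMAP (cat.), CH2Cl2, 0 °C to rt
Reagents that add atoms: acetic anhydride, CC(=O)OC(C)=O
Why: Acylation of a secondary alcohol with retention at the carbinol carbon, which installs the final 15-acetate (15S) at the outset.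

**Step 2**
Reactants: 2 (S)-oct-1-en-3-yl acetate; 3 (E)-but-2-enal (crotonaldehyde, excess)
Product: 4 (2E,4S)-1-oxonon-2-en-4-yl acetate
Conditions: second-generation Hoveyda–Grubbs catalyst (5 mol%), CH2Cl2, 40 °C
Reagents that add atoms: none
Why: Olefin cross-metathesis of a terminal allylic acetate with an enal partner should give the conjugated E-enal under thermodynamic control with loss of propene, leaving the acetoxy-bearing stereocentre untouched.

**Step 3**
Reactants: 4 (2E,4S)-1-oxonon-2-en-4-yl acetate
Product: 5 (4E,6S)-3-hydroxyundeca-1,4-dien-6-yl acetate (both C3 epimers)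
Conditions: vinylMgBr (1.1 equiv), THF, −78 °C; aq. NH4Cl
Reagents that add atoms: vinylmagnesium bromide, C=C[Mg]Br
Why: Grignard 1,2-addition to the enal is much faster at −78 °C than attack on the acetate; the new carbinol centre is formed without control, which is harmless because step 4 ionises it.

**Step 4**
Reactants: 5 (4E,6S)-3-hydroxyundeca-1,4-dien-6-yl acetate; 6 9-oxononanoic acid (2 equiv)
Product: 7 (8R,9R,10E,12S)-12-acetoxy-9-ethenyl-8-formylheptadec-10-enoic acid
Conditions: [Ir(cod)Cl]2 (3 mol%), (R)-binaphthol-derived dibenzo[b,f]azepine phosphoramidite–olefin ligand (12 mol%), (S)-2-[bis(3,5-bis(trifluoromethyl)phenyl)(trimethylsilyloxy)methyl]pyrrolidine (15 mol%), (MeO)2P(O)OH (50 mol%), ClCH2CH2Cl, 25 °C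
Reagents that add atoms: none
Why: In this stereodivergent iridium/amine dual-catalytic α-allylation of a linear aldehyde, the acid-assisted iridium catalyst should ionise both epimers of 5 to one allyl complex with loss of water and direct attack to its substituted terminus, the ligand fixing the vinyl-bearing centre (9R, prostanoid C12), while the enamine of 6 is attacked on the face away from the diarylmethyl group, fixing the α-centre (8R, prostanoid C8).

**Step 5**
Reactants: 7 (8R,9R,10E,12S)-12-acetoxy-9-ethenyl-8-formylheptadec-10-enoic acid
Product: 8 (8R,9R,10E,12S)-12-acetoxy-9-ethenyl-8-[(1RS)-1-hydroxyprop-2-en-1-yl]heptadec-10-enoic acid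
Conditions: vinylMgBr (2.2 equiv), THF, −78 °C; aq. NH4Cl, then 1 M HCl to pH 4
Reagents that add atoms: vinylmagnesium bromide, C=C[Mg]Br
Why: The first equivalent of Grignard reagent deprotonates the acid (giving ethene) and the second adds to the aldehyde faster than to the acetate or the carboxylate; the new carbinol centre is uncontrolled and is erased by the oxidation in step 6.

**Step 6**
Reactants: 8 (8R,9R,10E,12S)-12-acetoxy-9-ethenyl-8-[(1RS)-1-hydroxyprop-2-en-1-yl]heptadec-10-enoic acid
Product: 9 (8R,9R,10E,12S)-12-acetoxy-9-ethenyl-8-(prop-2-enoyl)heptadec-10-enoic acid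
Conditions: Dess–Martin periodinane (1.3 equiv), CH2Cl2, 0 °C to rt
Reagents that add atoms: none
Why: Dess–Martin oxidation of the secondary allylic alcohol under mild, non-basic conditions should give the vinyl ketone without epimerising the adjacent C8 centre or touching the acid, the acetate or the olefins.

**Step 7**
Reactants: 9 (8R,9R,10E,12S)-12-acetoxy-9-ethenyl-8-(prop-2-enoyl)heptadec-10-enoic acid
Product: 10 7-[(1R,2S)-2-[(1E,3S)-3-acetoxyoct-1-en-1-yl]-5-oxocyclopent-3-en-1-yl]heptanoic acid (target; (13E,15S)-15-acetoxy-9-oxoprosta-10,13-dien-1-oic acid)
Conditions: second-generation Hoveyda–Grubbs catalyst (5 mol%), 1,4-benzoquinone (10 mol%), CH2Cl2 (0.005 M), 40 °C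
Reagents that add atoms: none
Why: A ruthenium alkylidene should load first onto the monosubstituted vinyl group on C12, the only unhindered electron-rich terminal olefin, and the resulting C11 alkylidene should then undergo intramolecular [2+2] cycloaddition and cycloreversion with the acryloyl C10=CH2, expelling ethene and forming the C10=C11 bond. The closest known reaction type is ring-closing metathesis of 1,6-dien-3-ones to cyclopent-2-enones. The only ring closed is the five-membered carbocycle C8–C9–C10–C11–C12, closed as a cycloalkene-forming metathesis between two terminal methylene olefins, which makes the ring olefin cis by necessity and delivers the enone at its final oxidation level. No stereocentre is created: C8, C12 and C15 are carried through unchanged under neutral, base-free conditions, and the 8,12-trans arrangement is in any case the thermodynamically preferred one for a 4,5-disubstituted cyclopent-2-enone. The step needs chemoselectivity for the C12 vinyl group over the internal E-C13=C14 olefin, which could also close a five-membered enone; this is secured by the branching at C12 and at the acetoxy-bearing C15 that flank that olefin, and high dilution suppresses intermolecular metathesis of the acryloyl group.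

**Compound list**
1 | (S)-oct-1-en-3-ol | CCCCC[C@@H](C=C)O | starting material
2 | (S)-oct-1-en-3-yl acetate | CCCCC[C@@H](C=C)OC(C)=O | intermediate
3 | (E)-but-2-enal (crotonaldehyde) | C/C=C/C=O | starting material
4 | (2E,4S)-1-oxonon-2-en-4-yl acetate | CCCCC[C@@H](/C=C/C=O)OC(C)=O | intermediate
5 | (4E,6S)-3-hydroxyundeca-1,4-dien-6-yl acetate (both C3 epimers) | CCCCC[C@@H](/C=C/C(O)C=C)OC(C)=O | intermediate
6 | 9-oxononanoic acid | O=CCCCCCCCC(=O)O | starting material
7 | (8R,9R,10E,12S)-12-acetoxy-9-ethenyl-8-formylheptadec-10-enoic acid | CCCCC[C@@H](/C=C/[C@@H](C=C)[C@H](C=O)CCCCCCC(=O)O)OC(C)=O | intermediate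
8 | (8R,9R,10E,12S)-12-acetoxy-9-ethenyl-8-[(1RS)-1-hydroxyprop-2-en-1-yl]heptadec-10-enoic acid | CCCCC[C@@H](/C=C/[C@@H](C=C)[C@H](C(O)C=C)CCCCCCC(=O)O)OC(C)=O | intermediate
9 | (8R,9R,10E,12S)-12-acetoxy-9-ethenyl-8-(prop-2-enoyl)heptadec-10-enoic acid | CCCCC[C@@H](/C=C/[C@@H](C=C)[C@H](C(=O)C=C)CCCCCCC(=O)O)OC(C)=O | intermediate
10 | 7-[(1R,2S)-2-[(1E,3S)-3-acetoxyoct-1-en-1-yl]-5-oxocyclopent-3-en-1-yl]heptanoic acid | CCCCC[C@@H](/C=C/[C@H]1C=CC(=O)[C@@H]1CCCCCCC(=O)O)OC(C)=O | target

**Totals.** Total step count: 7. Longest linear sequence: 7 steps (1 → 2 → 4 → 5 → 7 → 8 → 9 → 10).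

**Steps most likely to fail**

Step 4. The enamine may attack the remote terminus of the iridium-bound dienyl cation, giving a conjugated diene instead of branched substitution at C12. The free acid or the C15 acetate may also interfere with ionisation. The fallback sets out from 4, uses 6, and comes back at 7. Ethynylmagnesium bromide (THF, −78 °C) should convert 4 into the alkenyl propargylic alcohol (4E,6S)-3-hydroxyundec-4-en-1-yn-6-yl acetate F1. A ruthenium-allenylidene/enamine propargylic alkylation ([Cp*RuCl(SMe)]2, NH4BF4, the same (S)-diarylprolinol silyl ether, toluene, rt) should then join F1 and 6 at the carbinol carbon with loss of water, the allenylidene leaving no ambiguity of position, to give (8R,9R,10E,12S)-12-acetoxy-9-ethynyl-8-formylheptadec-10-enoic acid F2. Here the amine sets C8, and any C12 epimer would be removed by chromatography. Semihydrogenation of the terminal alkyne (H2, Pd/CaCO3 poisoned with Pb(OAc)2, quinoline, EtOAc) should then return 7.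

Step 7. The electron-poor acryloyl group may be engaged too slowly, so that the C11 alkylidene oligomerises or ruthenium hydrides move the skipped olefins into conjugation. The fallback sets out from 8 and comes back at 10. Ring closure is carried out one oxidation level lower, on the electron-rich diene carbinol 8 with the same catalyst, to give (13E,15S)-15-acetoxy-9-hydroxyprosta-10,13-dien-1-oic acid F3 as both C9 epimers. Oxidation of this allylic cyclopentenol (MnO2, CH2Cl2, or Dess–Martin periodinane) should then give 10.

Step 5. The Grignard reagent may attack the C15 acetate or enolise the aldehyde with epimerisation at C8, while the magnesium carboxylate keeps the substrate poorly soluble. The fallback sets out from 7 and comes back at 8. It is a Nozaki–Hiyama–Kishi vinylation of 7 itself (vinyl bromide and CrCl2 in excess, NiCl2 cat., DMF, 25 °C; dilute acid work-up), the excess covering any reagent lost to the acidic proton. The vinylchromium reagent is not basic enough to enolise the aldehyde and does not add to esters, so 8 should form directly.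

**Further compounds**
F1 | step 4 | (4E,6S)-3-hydroxyundec-4-en-1-yn-6-yl acetate (both C3 epimers) | CCCCC[C@@H](/C=C/C(O)C#C)OC(C)=O
F2 | step 4 | (8R,9R,10E,12S)-12-acetoxy-9-ethynyl-8-formylheptadec-10-enoic acid | CCCCC[C@@H](/C=C/[C@@H](C#C)[C@H](C=O)CCCCCCC(=O)O)OC(C)=O
F3 | step 7 | (13E,15S)-15-acetoxy-9-hydroxyprosta-10,13-dien-1-oic acid (both C9 epimers) | CCCCC[C@@H](/C=C/[C@H]1C=CC(O)[C@@H]1CCCCCCC(=O)O)OC(C)=O
F0 | step 5 | none | none
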